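**Plan**

- Retrosynthetic cuts: the C11–O aryl ether (umbelliferone plus a diol), then C8=C12 (methylenation of a 12-nor Δ6-8-ketone), then C6–C7 and C5–C10 together by an intramolecular Diels–Alder reaction, which opens rings A and B to an acyclic deca-1,7,9-triene.
- Enabling feature: ring B (C5, C6, C7, C8, C9, C10) shares only the C5–C10 bond with ring A. With C8 at the ketone level it is a cyclohexene enol ether C8=C9, i.e. diene C7=C8–C9=C10 plus dienophile C5=C6, and C1–C4 of ring A is the tether.
- Helpers: a phenylsulfonyl group on C6 activates the dienophile and later leaves to give C6=C7; an ethoxy group on C8 is the masked ketone that becomes C8=C12. Both are gone by step 13.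
- Forward order: the chain is built linearly (aldol, hydroxymethylation, carbomagnesiation/iodination, olefination, Stille coupling; steps 1–10), rings A and B form together in step 11, then C6=C7, C12 and the coumarin ether follow.
- Stereochemistry: C3 from an oxazaborolidinone-promoted aldol; C5 and C10 from the chair-like anti transition state of the cycloaddition, controlled by C3 and by the E geometry of C9=C10 (from syn-carbomagnesiation); C9 by axial protonation and equilibration next to the C8 ketone.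

Key step: step 11

Numbering: drimane numbering is used throughout (C1–C10 decalin, gem-dimethyl on C4, angular methyl on C10, C11 = CH2O on C9, C12 = exocyclic carbon on C8); α is the face of H-5, β that of the C10 methyl.

Assumption: the oxazaborolidinone made from N-tosyl-D-valine is taken to deliver the (3S)-aldol 4; the L-valine reagent would be used if the opposite sense were found.

**Route**

Step 1
Reactants: 1 pent-4-yn-1-ol
Product: 2 pent-4-ynal
Conditions: TEMPO (10 mol %), PhI(OAc)2, CH2Cl2, rt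
Reagents that add atoms: none
Why: Oxoammonium-mediated oxidation of a primary alcohol stops at the aldehyde and leaves the terminal alkyne untouched; the volatile aldehyde is used as a dried CH2Cl2 solution.

Step 2
Reactants: 2 pent-4-ynal; 3 1-methoxy-2-methyl-1-(trimethylsilyloxy)prop-1-ene
Product: 4 methyl (3S)-3-hydroxy-2,2-dimethylhept-6-ynoate
Conditions: N-tosyl-D-valine, BH3·THF, CH2Cl2, 0 °C → rt; then 2 and 3, −78 °C; pH 7 buffer
Reagents that add atoms: none
Why: Mukaiyama aldol addition promoted by the valine-derived oxazaborolidinone (Kiyooka aldol), which binds the aldehyde and exposes one face to the isobutyrate silyl ketene acetal, so that C3 is set next to the future C4 gem-dimethyl group.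

Step 3
Reactants: 4 methyl (3S)-3-hydroxy-2,2-dimethylhept-6-ynoate
Product: 5 methyl (3S)-3-[(tert-butyldimethylsilyl)oxy]-2,2-dimethylhept-6-ynoate
Conditions: TBSOTf, 2,6-lutidine, CH2Cl2, −78 → 0 °C
Reagents that add atoms: tert-butyldimethylsilyl triflate, CC(C)(C)[Si](C)(C)OS(=O)(=O)C(F)(F)F
Why: Silylation of a hindered secondary alcohol with the silyl triflate blocks retro-aldol cleavage and supplies the bulky C3 substituent that later steers the cycloaddition.

Step 4
Reactants: 5 methyl (3S)-3-[(tert-butyldimethylsilyl)oxy]-2,2-dimethylhept-6-ynoate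
Product: 6 (3S)-3-[(tert-butyldimethylsilyl)oxy]-2,2-dimethylhept-6-yn-1-ol
Conditions: DIBAL-H (3 equiv), CH2Cl2, −78 → 0 °C; Rochelle salt work-up
Reagents that add atoms: none
Why: Hydride reduction of the ester to the primary alcohol (C5); at or below 0 °C the terminal alkyne is not hydroaluminated and the silyl ether is stable.

Step 5
Reactants: 6 (3S)-3-[(tert-butyldimethylsilyl)oxy]-2,2-dimethylhept-6-yn-1-ol
Product: 7 (6S)-6-[(tert-butyldimethylsilyl)oxy]-7,7-dimethyloct-2-yne-1,8-diol
Conditions: n-BuLi (2.2 equiv), THF, −78 → −20 °C; (CH2O)n, −20 °C → rt; H2O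
Reagents that add atoms: formaldehyde (from paraformaldehyde), C=O
Why: The acetylide carbon of the alkoxide–acetylide dianion adds to formaldehyde (alkynylation of an aldehyde), which installs C11 as the propargylic alcohol that directs step 6.

Step 6
Reactants: 7 (6S)-6-[(tert-butyldimethylsilyl)oxy]-7,7-dimethyloct-2-yne-1,8-diol
Product: 9 (2E,6S)-6-[(tert-butyldimethylsilyl)oxy]-2-iodo-3,7,7-trimethyloct-2-ene-1,8-diol, via alkenylmagnesium bromide 8 (not isolated)
Conditions: MeMgBr (6 equiv), Fe(acac)3 (15 mol %), THF, −78 → 0 °C; then I2, THF, −78 °C → rt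
Reagents that add atoms: methylmagnesium bromide, C[Mg]Br; iodine, II
Why: Alkoxide-directed iron-catalysed syn-carbomagnesiation of the propargylic alcohol puts the methyl group on the distal alkyne carbon (C10) and magnesium on C9, and iodinolysis with retention should give the tetrasubstituted iodoalkene with CH3 cis to I and C1 cis to C11.

Step 7
Reactants: 9 (2E,6S)-6-[(tert-butyldimethylsilyl)oxy]-2-iodo-3,7,7-trimethyloct-2-ene-1,8-diol
Product: 10 (3S,6E)-3-[(tert-butyldimethylsilyl)oxy]-8-[(tert-butyldiphenylsilyl)oxy]-7-iodo-2,2,6-trimethyloct-6-en-1-ol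
Conditions: TBDPSCl (1.05 equiv), imidazole, CH2Cl2, −20 → 0 °C
Reagents that add atoms: tert-butyl(chloro)diphenylsilane, CC(C)(C)[Si](Cl)(c1ccccc1)c1ccccc1
Why: Silylation with the bulky chlorosilane should select the unhindered allylic primary hydroxyl (C11) over the neopentyl one (C5), and the acid-stable silyl ether is a poor leaving group β to the later C8 ketone.

Step 8
Reactants: 10 (3S,6E)-3-[(tert-butyldimethylsilyl)oxy]-8-[(tert-butyldiphenylsilyl)oxy]-7-iodo-2,2,6-trimethyloct-6-en-1-ol
Product: 11 (3S,6E)-3-[(tert-butyldimethylsilyl)oxy]-8-[(tert-butyldiphenylsilyl)oxy]-7-iodo-2,2,6-trimethyloct-6-enal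
Conditions: Dess–Martin periodinane, CH2Cl2, 0 °C → rt
Reagents that add atoms: none
Why: Dess–Martin oxidation converts the hindered neopentyl alcohol into the aldehyde, which has no α-hydrogen and so cannot epimerise or enolise.

Step 9
Reactants: 11 (3S,6E)-3-[(tert-butyldimethylsilyl)oxy]-8-[(tert-butyldiphenylsilyl)oxy]-7-iodo-2,2,6-trimethyloct-6-enal
Product: 12 {[(1E,4S,7E)-4-[(tert-butyldimethylsilyl)oxy]-9-[(tert-butyldiphenylsilyl)oxy]-8-iodo-3,3,7-trimethylnona-1,7-dien-1-yl]sulfonyl}benzene
Conditions: (EtO)2P(O)CH2SO2Ph, NaH, THF, 0 °C; then 11, 0 °C → rt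
Reagents that add atoms: diethyl [(phenylsulfonyl)methyl]phosphonate, CCOP(=O)(CS(=O)(=O)c1ccccc1)OCC
Why: Horner–Wadsworth–Emmons olefination with the sulfonyl-stabilised phosphonate adds C6 and should give the (E)-vinyl sulfone, the activated dienophile C5=C6.

Step 10
Reactants: 12 {[(1E,4S,7E)-4-[(tert-butyldimethylsilyl)oxy]-9-[(tert-butyldiphenylsilyl)oxy]-8-iodo-3,3,7-trimethylnona-1,7-dien-1-yl]sulfonyl}benzene
Product: 13 {[(1E,4S,7E)-4-[(tert-butyldimethylsilyl)oxy]-8-{[(tert-butyldiphenylsilyl)oxy]methyl}-9-ethoxy-3,3,7-trimethyldeca-1,7,9-trien-1-yl]sulfonyl}benzene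
Conditions: CH2=C(OEt)SnBu3, Pd2(dba)3 (5 mol %), AsPh3 (20 mol %), CuI (10 mol %), NMP, 50 °C; filtration through Et3N-deactivated silica
Reagents that add atoms: tributyl(1-ethoxyvinyl)stannane, CCOC(=C)[Sn](CCCC)(CCCC)CCCC
Why: Stille coupling (oxidative addition of zerovalent palladium into C–I, copper-assisted transmetalation, reductive elimination) retains the alkene geometry and adds C7 and C8 as an electron-rich 2-ethoxy diene, the masked C8 ketone.

Step 11
Reactants: 13 {[(1E,4S,7E)-4-[(tert-butyldimethylsilyl)oxy]-8-{[(tert-butyldiphenylsilyl)oxy]methyl}-9-ethoxy-3,3,7-trimethyldeca-1,7,9-trien-1-yl]sulfonyl}benzene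
Product: 14 trans-fused cycloadduct, 8-ethoxy-6α-(phenylsulfonyl)-3β-[(tert-butyldimethylsilyl)oxy]-11-[(tert-butyldiphenylsilyl)oxy]-12-nordrim-8-ene (5α-H, 10β-CH3)
Conditions: degassed toluene (0.01 M), BHT (cat.), sealed tube, 150 °C
Reagents that add atoms: none
Why: Concerted, asynchronous thermal [4+2] cycloaddition in which the 2-ethoxy diene C7=C8–C9=C10 adds suprafacially to the sulfonyl-activated (E)-alkene C5=C6 and forms C6–C7 and C5–C10 at once; the closest known reaction type is the type 1 intramolecular Diels–Alder reaction of 1-sulfonyl-deca-1,7,9-trienes. Ring B closes as the six-membered [4+2] ring and ring A closes at the same time through the four-carbon tether C1–C4 in a chair-like fused (not bridged) mode, the only mode this tether length allows. The trans relation of C5 and C10 should come from the anti transition state (tether exo, sulfonyl endo), which is reachable because the E geometry of C9=C10 holds C1 on the outside of the diene, and which puts the small methyl group, not C9, into the axial site 1,3 to the axial C4 methyl. The absolute sense comes from C3, whose bulky silyloxy group stays equatorial on the chair-like tether, so that H-5 ends up α and CH3-10 β relative to the 3β oxygen. C6 (sulfonyl α, trans to C4) follows from the retained E geometry of the dienophile and is erased in step 12. The step needs trans over cis fusion, one diene face and a rate above that of the 1,5-hydrogen shift of the cis-methyl diene; the endo-directing sulfone, the equatorial preference at C3 and the gem-dimethyl (reactive-rotamer) effect at C4 are what should secure these.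

Step 12
Reactants: 14 trans-fused cycloadduct (8-ethoxy-6α-phenylsulfonyl-12-nordrim-8-ene bis-silyl ether)
Product: 16 3β-[(tert-butyldimethylsilyl)oxy]-11-[(tert-butyldiphenylsilyl)oxy]-12-nordrim-6-en-8-one (5α-H, 9α-H, 10β-CH3), via β-sulfonyl ketone 15 (not isolated)
Conditions: 1 M HCl (aq), THF, 0 °C; then DBU, CH2Cl2, 0 °C → rt
Reagents that add atoms: water, O
Why: Enol ether hydrolysis protonates C9 from the α face (axial, anti to the C10 methyl), and DBU then expels benzenesulfinate from C6 by E1cB elimination through the C7 enolate, which fixes the double bond at C6=C7 and leaves C9 as its more stable epimer with the CH2OSi group equatorial.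

Step 13
Reactants: 16 3β-[(tert-butyldimethylsilyl)oxy]-11-[(tert-butyldiphenylsilyl)oxy]-12-nordrim-6-en-8-one
Product: 17 3β-[(tert-butyldimethylsilyl)oxy]-11-[(tert-butyldiphenylsilyl)oxy]drima-6,8(12)-diene
Conditions: Ph3PCH3Br, KOtBu, THF, 0 °C → rt; then 16, rt → 40 °C
Reagents that add atoms: methyltriphenylphosphonium bromide, C[P+](c1ccccc1)(c1ccccc1)c1ccccc1.[Br-]
Why: Wittig methylenation by 1,2-addition of the non-stabilised ylide to the conjugated ketone adds C12 and gives the C6=C7–C8=C12 diene; C9 is already the thermodynamic epimer, so transient enolisation should do no harm.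

Step 14
Reactants: 17 3β-[(tert-butyldimethylsilyl)oxy]-11-[(tert-butyldiphenylsilyl)oxy]drima-6,8(12)-diene
Product: 18 drima-6,8(12)-diene-3β,11-diol
Conditions: TBAF (5 equiv), THF, 50 °C
Reagents that add atoms: none
Why: Fluoride-mediated desilylation removes both silyl ethers under non-acidic conditions that the exocyclic diene tolerates; the hindered 3β ether needs the gentle heating.

Step 15
Reactants: 18 drima-6,8(12)-diene-3β,11-diol; 19 7-hydroxycoumarin (umbelliferone)
Product: 20 7-{[3β-hydroxydrima-6,8(12)-dien-11-yl]oxy}-2H-chromen-2-one (target)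
Conditions: PPh3, DIAD, THF, 0 °C → rt
Reagents that add atoms: none
Why: Mitsunobu etherification, in which the oxyphosphonium salt should form only at the primary C11 hydroxyl (the 3β hydroxyl is secondary and flanked by the gem-dimethyl group) and is displaced by the acidic phenol in an SN2 step at CH2 that touches no stereocentre.

**Compound list**

1 | pent-4-yn-1-ol | C#CCCCO | starting material
2 | pent-4-ynal | C#CCCC=O | intermediate
3 | 1-methoxy-2-methyl-1-(trimethylsilyloxy)prop-1-ene | COC(O[Si](C)(C)C)=C(C)C | starting material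
4 | methyl (3S)-3-hydroxy-2,2-dimethylhept-6-ynoate | COC(=O)C(C)(C)[C@@H](O)CCC#C | intermediate
5 | methyl (3S)-3-[(tert-butyldimethylsilyl)oxy]-2,2-dimethylhept-6-ynoate | COC(=O)C(C)(C)[C@@H](O[Si](C)(C)C(C)(C)C)CCC#C | intermediate
6 | (3S)-3-[(tert-butyldimethylsilyl)oxy]-2,2-dimethylhept-6-yn-1-ol | OCC(C)(C)[C@@H](O[Si](C)(C)C(C)(C)C)CCC#C | intermediate
7 | (6S)-6-[(tert-butyldimethylsilyl)oxy]-7,7-dimethyloct-2-yne-1,8-diol | OCC(C)(C)[C@@H](O[Si](C)(C)C(C)(C)C)CCC#CCO | intermediate
8 | alkenylmagnesium bromide: the 1,8-bis(bromomagnesium alkoxide) of the (6S)-2-(bromomagnesio)-3,7,7-trimethyl-6-silyloxyoct-2-ene-1,8-diol, magnesium on C2 cis to the C3 methyl | Br[Mg]OC/C([Mg]Br)=C(C)\CC[C@H](O[Si](C)(C)C(C)(C)C)C(C)(C)CO[Mg]Br | intermediate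
9 | (2E,6S)-6-[(tert-butyldimethylsilyl)oxy]-2-iodo-3,7,7-trimethyloct-2-ene-1,8-diol | OC/C(I)=C(C)\CC[C@H](O[Si](C)(C)C(C)(C)C)C(C)(C)CO | intermediate
10 | (3S,6E)-3-[(tert-butyldimethylsilyl)oxy]-8-[(tert-butyldiphenylsilyl)oxy]-7-iodo-2,2,6-trimethyloct-6-en-1-ol | CC(C)(C)[Si](OC/C(I)=C(C)\CC[C@H](O[Si](C)(C)C(C)(C)C)C(C)(C)CO)(c1ccccc1)c1ccccc1 | intermediate
11 | (3S,6E)-3-[(tert-butyldimethylsilyl)oxy]-8-[(tert-butyldiphenylsilyl)oxy]-7-iodo-2,2,6-trimethyloct-6-enal | CC(C)(C)[Si](OC/C(I)=C(C)\CC[C@H](O[Si](C)(C)C(C)(C)C)C(C)(C)C=O)(c1ccccc1)c1ccccc1 | intermediate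
12 | {[(1E,4S,7E)-4-[(tert-butyldimethylsilyl)oxy]-9-[(tert-butyldiphenylsilyl)oxy]-8-iodo-3,3,7-trimethylnona-1,7-dien-1-yl]sulfonyl}benzene | CC(C)(C)[Si](OC/C(I)=C(C)\CC[C@H](O[Si](C)(C)C(C)(C)C)C(C)(C)/C=C/S(=O)(=O)c1ccccc1)(c1ccccc1)c1ccccc1 | intermediate
13 | {[(1E,4S,7E)-4-[(tert-butyldimethylsilyl)oxy]-8-{[(tert-butyldiphenylsilyl)oxy]methyl}-9-ethoxy-3,3,7-trimethyldeca-1,7,9-trien-1-yl]sulfonyl}benzene | CC(C)(C)[Si](OC/C(C(=C)OCC)=C(C)\CC[C@H](O[Si](C)(C)C(C)(C)C)C(C)(C)/C=C/S(=O)(=O)c1ccccc1)(c1ccccc1)c1ccccc1 | intermediate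
14 | 8-ethoxy-6α-(phenylsulfonyl)-3β-[(tert-butyldimethylsilyl)oxy]-11-[(tert-butyldiphenylsilyl)oxy]-12-nordrim-8-ene (trans-fused, 5α-H, 10β-CH3) | CCOC1=C(CO[Si](c3ccccc3)(c3ccccc3)C(C)(C)C)[C@@]2(C)CC[C@H](O[Si](C)(C)C(C)(C)C)C(C)(C)[C@@H]2[C@@H](S(=O)(=O)c3ccccc3)C1 | intermediate
15 | 6α-(phenylsulfonyl)-3β-[(tert-butyldimethylsilyl)oxy]-11-[(tert-butyldiphenylsilyl)oxy]-12-nordriman-8-one (5α-H, 9α-H, 10β-CH3) | O=C1C[C@H](S(=O)(=O)c3ccccc3)[C@H]2C(C)(C)[C@@H](O[Si](C)(C)C(C)(C)C)CC[C@]2(C)[C@H]1CO[Si](c4ccccc4)(c4ccccc4)C(C)(C)C | intermediate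
16 | 3β-[(tert-butyldimethylsilyl)oxy]-11-[(tert-butyldiphenylsilyl)oxy]-12-nordrim-6-en-8-one (5α-H, 9α-H, 10β-CH3) | O=C1C=C[C@H]2C(C)(C)[C@@H](O[Si](C)(C)C(C)(C)C)CC[C@]2(C)[C@H]1CO[Si](c3ccccc3)(c3ccccc3)C(C)(C)C | intermediate
17 | 3β-[(tert-butyldimethylsilyl)oxy]-11-[(tert-butyldiphenylsilyl)oxy]drima-6,8(12)-diene | C=C1C=C[C@H]2C(C)(C)[C@@H](O[Si](C)(C)C(C)(C)C)CC[C@]2(C)[C@H]1CO[Si](c3ccccc3)(c3ccccc3)C(C)(C)C | intermediate
18 | drima-6,8(12)-diene-3β,11-diol | C=C1C=C[C@H]2C(C)(C)[C@@H](O)CC[C@]2(C)[C@H]1CO | intermediate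
19 | 7-hydroxycoumarin (umbelliferone) | Oc1ccc2ccc(=O)oc2c1 | starting material
20 | 7-{[3β-hydroxydrima-6,8(12)-dien-11-yl]oxy}-2H-chromen-2-one | C=C1C=C[C@H]2C(C)(C)[C@@H](O)CC[C@]2(C)[C@H]1COc1ccc2ccc(=O)oc2c1 | target

**Step count and risks**

Total steps: 15. Longest linear sequence: 15 (steps 1–15 from pent-4-yn-1-ol).

Step 11 is the most likely to fail. The cycloaddition may be too slow at temperatures that the cis-methyl diene tolerates before its 1,5-hydrogen shift sets in, or the cis-fused pathway may compete. The fallback changes the dienophile to a nitroalkene, which should react near room temperature with a stronger endo preference. It sets out from aldehyde 11. Stille coupling as in step 10 would give the diene aldehyde F1. A Henry reaction with nitromethane and catalytic base would give the nitro alcohol F2, as a mixture at the carbinol carbon. Dehydration with MsCl and Et3N would give the (E)-nitro triene F3, which should cyclise in toluene at 25–80 °C to the 6α-nitro cycloadduct F4. The conditions of step 12 would hydrolyse this to the β-nitro ketone F5 and eliminate nitrous acid, and the route is rejoined at enone 16.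

Step 6 is the next risk. The carbomagnesiation may be incomplete or unselective in its regiochemistry, or the alkene geometry may be lost before iodinolysis. The fallback uses conjugate addition to an ynoate, where the regiochemistry is fixed by the ester, and sets out from alcohol 6. Double methoxycarbonylation (n-BuLi, 2.1 equiv, then ClCO2Me) would give the ynoate carbonate F6. Syn-addition of Me2CuLi in THF at −78 °C would give the alkenylcuprate F7, which is trapped in the same flask with I2 as the (E)-α-iodo enoate F8. DIBAL-H would reduce the ester and cleave the carbonate, and the route is rejoined at iodo diol 9.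

Step 15 is the third risk. The activated oxyphosphonium salt may eliminate across C9–C11, since H-9 is allylic, or substitution at the β-branched CH2 next to quaternary C10 may be sluggish. The fallback reverses the polarity so that C11–O is never activated. It sets out from diol 18 and uses a palladium-catalysed C–O cross-coupling of the primary hydroxyl with 7-bromocoumarin (O=c1ccc2ccc(Br)cc2o1) under [(allyl)PdCl]2, RockPhos and Cs2CO3 in toluene at 90 °C. The hindered 3β hydroxyl should not couple, and the route is rejoined directly at target 20; this fallback makes no new compound (F0).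

**Further compounds**

F1 | step 11 | (3S,6E)-3-[(tert-butyldimethylsilyl)oxy]-7-{[(tert-butyldiphenylsilyl)oxy]methyl}-8-ethoxy-2,2,6-trimethylnona-6,8-dienal | CC(C)(C)[Si](OC/C(C(=C)OCC)=C(C)\CC[C@H](O[Si](C)(C)C(C)(C)C)C(C)(C)C=O)(c1ccccc1)c1ccccc1
F2 | step 11 | nitro alcohol from F1 and nitromethane (both epimers at the new carbinol carbon) | CC(C)(C)[Si](OC/C(C(=C)OCC)=C(C)\CC[C@H](O[Si](C)(C)C(C)(C)C)C(C)(C)C(O)C[N+](=O)[O-])(c1ccccc1)c1ccccc1
F3 | step 11 | (1E,4S,7E)-1-nitro analogue of triene 13 | CC(C)(C)[Si](OC/C(C(=C)OCC)=C(C)\CC[C@H](O[Si](C)(C)C(C)(C)C)C(C)(C)/C=C/[N+](=O)[O-])(c1ccccc1)c1ccccc1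
F4 | step 11 | 8-ethoxy-6α-nitro-3β-[(tert-butyldimethylsilyl)oxy]-11-[(tert-butyldiphenylsilyl)oxy]-12-nordrim-8-ene | CCOC1=C(CO[Si](c3ccccc3)(c3ccccc3)C(C)(C)C)[C@@]2(C)CC[C@H](O[Si](C)(C)C(C)(C)C)C(C)(C)[C@@H]2[C@@H]([N+](=O)[O-])C1
F5 | step 11 | 6α-nitro-3β-[(tert-butyldimethylsilyl)oxy]-11-[(tert-butyldiphenylsilyl)oxy]-12-nordriman-8-one | O=C1C[C@H]([N+](=O)[O-])[C@H]2C(C)(C)[C@@H](O[Si](C)(C)C(C)(C)C)CC[C@]2(C)[C@H]1CO[Si](c3ccccc3)(c3ccccc3)C(C)(C)C
F6 | step 6 | methyl (6S)-6-[(tert-butyldimethylsilyl)oxy]-8-[(methoxycarbonyl)oxy]-7,7-dimethyloct-2-ynoate | COC(=O)OCC(C)(C)[C@@H](O[Si](C)(C)C(C)(C)C)CCC#CC(=O)OC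
F7 | step 6 | lithium alkenyl(methyl)cuprate from F6, copper on C2 cis to the C3 methyl | COC(=O)OCC(C)(C)[C@@H](O[Si](C)(C)C(C)(C)C)CC/C(C)=C(/[Cu-]C)C(=O)OC.[Li+]
F8 | step 6 | methyl (2E,6S)-6-[(tert-butyldimethylsilyl)oxy]-2-iodo-8-[(methoxycarbonyl)oxy]-3,7,7-trimethyloct-2-enoate | COC(=O)OCC(C)(C)[C@@H](O[Si](C)(C)C(C)(C)C)CC/C(C)=C(/I)C(=O)OC
F0 | step 15 | none | none
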